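The runs were computed with made-up constants, and the scatter is random.

Constants first: the one to hand over is c, the loss concentration, the [Q] at which L goes to waste as fast as it goes to X.

| flask | Q | L | remark | time | volume of the second phase over the first |
|---|---|---|---|---|---|
| dusk | 0.010 M | 0.022 M | run made earlier |  |  |
| midnight | 0.040 M | 0.022 M | run made earlier |  |  |
| dawn | 0.020 M | 0.011 M | run made earlier |  |  |
| flask | 0.020 M | 0.0220 M |  | 10 d | 0.25 |

| run | time / d | X / % |
|---|---|---|
| dusk | 3.00 | 49.8 |
| dusk | 6.00 | 49.7 |
| dusk | 10.0 | 48.7 |
| dusk | 12.0 | 47.8 |
| midnight | 1.04 | 30.9 |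
| midnight | 2.00 | 32.0 |
| midnight | 5.00 | 31.1 |
| midnight | 12.0 | 31.1 |
| dawn | 1.67 | 23.0 |
| dawn | 4.00 | 23.1 |
| dawn | 8.00 | 22.7 |
| dawn | 12.0 | 22.9 |

(scatter of a reading: 0.5 percentage points)

- in the second phase: L; everything else is in the first
- charges count per volume of the first phase; a concentration in a rate is the amount of a species over the volume of its own phase; every rate counts per litre of the first phase
- the earlier runs hold the two phases in the same ratio of volumes as the flask asked about

- amount of X at 10 d, in percent of the Q charged
- the change that raises the amount of X at 10 d, in percent of the Q charged most ("none" if none brings more than 2 percentage points) (gamma / theta / none)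
- amount of X at 10 d, in percent of the Q charged, after gamma

L acts as the limiting reagent. If each L either meets Q or is lost by a first-order path, then [L] charged = [Q] consumed + c·ln([Q] charged/[Q] left). The plateaus of dusk, midnight and dawn give 0.0247 M, 0.0257 M and 0.0245 M, so the loss concentration c is 0.0249 M.

This flask's [Q] lies midway on a log scale between dusk and midnight, so the mean of their plateaus, 40.4%, is the start. Then just the correction is reckoned. At that start the balance leaves 9.78 × 10⁻⁴ M of L unaccounted for, and full yield costs 0.0619 M at that slope. X therefore rises by 1.6 percentage points to 42.0%.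

Expect that much X at 10 d, perhaps slightly less: the last two dusk readings average 48.2% and the first two 49.8%, a small drift in readings with a scatter of 0.5 points. Leave the transfer alone: it stands nowhere in the balance, so gamma should change nothing. L is the lever: with 0.0630 M as the slope at that yield, the straight-line step for theta gives 35 points, against a threshold of 2 points.

The forecast says 41.5%, theta, and 42% after gamma: “Transfer sets only the speed”.

The flask gives 41.4%, theta with 27 points, and 41.4% after gamma.

    Z ⇌ L, rate k1*([Z] - [L]/K1) per volume of the first phase (partition coefficient = 0.360, kL = 1.00 h⁻¹)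
    Q + Z → X (k = 4.00 M⁻¹ h⁻¹)
    Z → E (k = 0.0990 h⁻¹)
    X → G (k = 8.40 × 10⁻⁵ h⁻¹)

Without the step from Z to E, X in this flask at 10 d climbs from 41.4% to 96.4%. So c weighs that step against capture by Q. In this flask, c·ln gives 0.0137 M, and E stands at 0.0136 M. With 0.0050 M of Q, two correction steps from this flask's yield give 55.1%, then 53.9% of Q consumed. That neighbour flask ends with 45.9% of its Q left and 53.1% as X.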